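**Retrosynthetic overview**
- Sanggenol C comes from its 5,7-bis-MOM ether. The last step only frees two phenols and touches no stereocentre.
- The bis-MOM flavanonol is cut into an A-ring aryl chloromethyl ketone and 3-geranyl-4-silyloxybenzaldehyde. C2–C3 is formed by a catalytic asymmetric Darzens reaction and O1–C2 by a desilylative 6-endo epoxide opening, both in one flask.
- Ring order: rings A and B are bought as arenes. The oxirane forms first and the dihydropyranone C ring second, in the same operation. The catalyst sets C3, and inversion plus the trans preference sets C2.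
- The chloroketone comes from phloracetophenone by C-prenylation, 4,6-bis-MOM protection and one-pot O-TIPS/α-chlorination. The OH left free sits next to the prenyl group, becomes O1, and so fixes the 8-prenyl pattern.
- The aldehyde comes from 4-hydroxybenzaldehyde and geranyl bromide by ortho C-geranylation, followed by TIPS protection.

Assumption: the SMILES is read as (2R,3R), i.e. 2,3-trans, with an (E)-geranyl chain. One step means one isolated product.

**Step 1**
Reactants: 1 2',4',6'-trihydroxyacetophenone; 2 prenyl bromide (1-bromo-3-methylbut-2-ene, 0.9 equiv)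
Product: 3 1-[2,4,6-trihydroxy-3-(3-methylbut-2-enyl)phenyl]ethanone
Conditions: KOH (1.1 equiv), H2O, 0 °C → rt
Reagents that add atoms: none
Why: Phenolate C-alkylation (SN2): in water the hydrogen-bonded phloroglucinol-type phenolate reacts through carbon, and because the two free ring positions of 1 are equivalent only one mono-C-prenyl isomer can form (sub-stoichiometric 2 limits diprenylation).

**Step 2**
Reactants: 3 1-[2,4,6-trihydroxy-3-(3-methylbut-2-enyl)phenyl]ethanone
Product: 4 1-[2-hydroxy-4,6-bis(methoxymethoxy)-3-(3-methylbut-2-enyl)phenyl]ethanone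
Conditions: MOMCl (2.2 equiv), K2CO3, acetone, 0 °C → rt
Reagents that add atoms: chloromethyl methyl ether (MOMCl) COCCl
Why: Williamson-type ether formation under steric and chelation control: the unchelated 4-OH and the less hindered 6-OH react while the OH wedged between prenyl and acetyl stays free (the selectivity known for partial O-alkylation of 3-alkylphloracetophenones), and this OH is the future O1 that fixes the 8-prenyl pattern.

**Step 3**
Reactants: 4 1-[2-hydroxy-4,6-bis(methoxymethoxy)-3-(3-methylbut-2-enyl)phenyl]ethanone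
Product: 7 2-chloro-1-[4,6-bis(methoxymethoxy)-3-(3-methylbut-2-enyl)-2-(triisopropylsilyloxy)phenyl]ethanone, via O-TIPS methyl ketone 5 (not isolated), via TMS enol ether 6 (not isolated)
Conditions: TIPSOTf (1.1 equiv), Et3N (4 equiv), CH2Cl2, 0 °C; TMSOTf (1.3 equiv), 0 °C; then NCS (1.05 equiv), −78 → 0 °C
Reagents that add atoms: triisopropylsilyl triflate CC(C)[Si](OS(=O)(=O)C(F)(F)F)(C(C)C)C(C)C; N-chlorosuccinimide O=C1CCC(=O)N1Cl; trimethylsilyl triflate C[Si](C)(C)OS(=O)(=O)C(F)(F)F (its Me3Si is carried by 6 only)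
Why: Phenol O-silylation, soft enolisation to the enol silane and electrophilic α-chlorination in one pot: the enol silane outruns the trisubstituted alkene towards NCS, and TIPS is chosen because it neither migrates to an enolate oxygen nor falls to hydroxide in step 6.

**Step 4**
Reactants: 8 4-hydroxybenzaldehyde; 9 geranyl bromide ((2E)-1-bromo-3,7-dimethylocta-2,6-diene)
Product: 10 3-[(2E)-3,7-dimethylocta-2,6-dienyl]-4-hydroxybenzaldehyde
Conditions: KOH (10 % aq), 0 °C → rt, 24 h
Reagents that add atoms: none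
Why: ortho-C-alkylation of an aqueous phenolate (the para position is blocked by CHO) by SN2 at the primary allylic carbon, so the E geometry is kept; the O-geranyl ether by-product is separated.

**Step 5**
Reactants: 10 3-[(2E)-3,7-dimethylocta-2,6-dienyl]-4-hydroxybenzaldehyde
Product: 11 3-[(2E)-3,7-dimethylocta-2,6-dienyl]-4-(triisopropylsilyloxy)benzaldehyde
Conditions: TIPSCl, imidazole, DMF, rt
Reagents that add atoms: triisopropylsilyl chloride CC(C)[Si](Cl)(C(C)C)C(C)C
Why: Standard silyl ether formation: it restores the electrophilicity of the aldehyde (no phenolate) and places a fluoride-labile trigger para to the future oxirane.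

**Step 6 (key step)**
Reactants: 7 2-chloro-1-[4,6-bis(methoxymethoxy)-3-(3-methylbut-2-enyl)-2-(triisopropylsilyloxy)phenyl]ethanone; 11 3-geranyl-4-(triisopropylsilyloxy)benzaldehyde (1.2 equiv)
Product: 14 (2R,3R)-2-(3-geranyl-4-hydroxyphenyl)-3-hydroxy-5,7-bis(methoxymethoxy)-8-prenylchroman-4-one, via trans-epoxy ketone 12 (not isolated), via epoxy diphenol 13 (not isolated)
Conditions: (i) N-[4-(trifluoromethyl)benzyl]cinchonidinium bromide (10 mol %), LiOH·H2O (2 equiv), n-Bu2O/CH2Cl2, 0 °C; (ii) same flask, no work-up: AcOH (5 equiv), TBAF (4 equiv), THF, 0 °C → rt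
Reagents that add atoms: none
Why: Proposed new method: inside the chiral ion pair (free 9-OH hydrogen-bonded to the enolate) the ammonium enolate of 7 adds to 11 and the chlorohydrin alkoxide closes by SN2 to the trans-(2R,3S)-oxirane 12; the closest known reaction is the phase-transfer asymmetric Darzens condensation of aryl chloromethyl ketones, whose nucleophilic conditions leave the three trisubstituted alkenes untouched, and the cinchoninium pseudoenantiomer is the drop-in if a first analytical run shows the opposite sense; buffered fluoride then frees only the 2'-OH next to the prenyl group and the 4-OH para to the oxirane, whose push (p-quinone-methide character) makes the benzylic C–O bond the one that breaks, so the 2'-OH closes 6-endo rather than 5-exo with inversion (closest known type: chalcone-epoxide to dihydroflavonol cyclisation); C3 keeps the catalyst-set R centre, C2 ends R and trans-diequatorial, which is also the thermodynamic result if the opening is SN1-like, and the 6'-OMOM cannot compete, so only the 8-prenyl isomer forms.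

**Step 7**
Reactants: 14 (2R,3R)-2-(3-geranyl-4-hydroxyphenyl)-3-hydroxy-5,7-bis(methoxymethoxy)-8-prenylchroman-4-one
Product: 15 sanggenol C, (2R,3R)-2-(3-geranyl-4-hydroxyphenyl)-3,5,7-trihydroxy-8-prenylchroman-4-one
Conditions: 3 M aq HCl (cat.), MeOH, 45 °C, 1 h
Reagents that add atoms: none
Why: Acid-catalysed acetal exchange (MOM cleavage) in methanol: dihydroflavonols hold their configuration under mild acid (any C2 equilibration through the benzylic cation returns to the favoured 2,3-trans isomer), and short contact at ≤45 °C avoids chroman formation from the o-prenyl and o-geranyl phenols.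

**Compound list**
1 | 2',4',6'-trihydroxyacetophenone | CC(=O)c1c(O)cc(O)cc1O | starting material
2 | prenyl bromide | CC(C)=CCBr | starting material
3 | 1-[2,4,6-trihydroxy-3-prenylphenyl]ethanone | CC(=O)c1c(O)cc(O)c(CC=C(C)C)c1O | intermediate
4 | 1-[2-hydroxy-4,6-bis(methoxymethoxy)-3-prenylphenyl]ethanone | CC(=O)c1c(OCOC)cc(OCOC)c(CC=C(C)C)c1O | intermediate
5 | 1-[4,6-bis(methoxymethoxy)-3-prenyl-2-(triisopropylsilyloxy)phenyl]ethanone (not isolated) | CC(=O)c1c(OCOC)cc(OCOC)c(CC=C(C)C)c1O[Si](C(C)C)(C(C)C)C(C)C | intermediate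
6 | trimethylsilyl enol ether of 5 (not isolated) | C=C(O[Si](C)(C)C)c1c(OCOC)cc(OCOC)c(CC=C(C)C)c1O[Si](C(C)C)(C(C)C)C(C)C | intermediate
7 | 2-chloro-1-[4,6-bis(methoxymethoxy)-3-prenyl-2-(triisopropylsilyloxy)phenyl]ethanone | O=C(CCl)c1c(OCOC)cc(OCOC)c(CC=C(C)C)c1O[Si](C(C)C)(C(C)C)C(C)C | intermediate
8 | 4-hydroxybenzaldehyde | O=Cc1ccc(O)cc1 | starting material
9 | geranyl bromide (E) | CC(C)=CCC/C(C)=C/CBr | starting material
10 | 3-geranyl-4-hydroxybenzaldehyde | CC(C)=CCC/C(C)=C/Cc1cc(C=O)ccc1O | intermediate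
11 | 3-geranyl-4-(triisopropylsilyloxy)benzaldehyde | CC(C)=CCC/C(C)=C/Cc1cc(C=O)ccc1O[Si](C(C)C)(C(C)C)C(C)C | intermediate
12 | [(2R,3S)-3-(3-geranyl-4-TIPSO-phenyl)oxiran-2-yl][4,6-bis(methoxymethoxy)-3-prenyl-2-TIPSO-phenyl]methanone (not isolated) | CC(C)=CCC/C(C)=C/Cc1cc([C@@H]2O[C@H]2C(=O)c3c(OCOC)cc(OCOC)c(CC=C(C)C)c3O[Si](C(C)C)(C(C)C)C(C)C)ccc1O[Si](C(C)C)(C(C)C)C(C)C | intermediate
13 | [(2R,3S)-3-(3-geranyl-4-hydroxyphenyl)oxiran-2-yl][2-hydroxy-4,6-bis(methoxymethoxy)-3-prenylphenyl]methanone (not isolated) | CC(C)=CCC/C(C)=C/Cc1cc([C@@H]2O[C@H]2C(=O)c3c(OCOC)cc(OCOC)c(CC=C(C)C)c3O)ccc1O | intermediate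
14 | (2R,3R)-5,7-bis-O-methoxymethyl sanggenol C | CC(C)=CCC/C(C)=C/Cc1cc([C@H]2Oc3c(CC=C(C)C)c(OCOC)cc(OCOC)c3C(=O)[C@@H]2O)ccc1O | intermediate
15 | sanggenol C (2R,3R) | CC(C)=CCC/C(C)=C/Cc1cc([C@H]2Oc3c(CC=C(C)C)c(O)cc(O)c3C(=O)[C@@H]2O)ccc1O | target

**Total step count:** 7.
**Longest linear sequence:** 5 (steps 1, 2, 3, 6, 7).

**Steps most likely to fail**

*Step 6.* The risks are:
- low conversion or low ee for a di-ortho-substituted aryl chloromethyl ketone reacting with an electron-rich aldehyde;
- retro-aldol of the chlorohydrin alkoxide;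
- premature silyl loss, which leads to the benzofuranone;
- aroyl migration of the labile epoxide.

The fallback sets out from 7 (with 11) and comes back at 12. Compound 7 is quaternised with PPh3 (NaI cat., toluene, 80 °C) to the phosphonium chloride F1. Aqueous NaOH/CH2Cl2 then gives the acylmethylenetriphenylphosphorane F2. A neutral Wittig olefination of 11 (toluene, 110 °C) gives the (E)-chalcone F3. Juliá–Colonna epoxidation of F3 (poly-L-leucine, urea·H2O2, DBU, THF) is again nucleophilic and therefore spares the alkenes. It delivers isolated (2R,3S)-12, which is taken to 14 with TBAF/AcOH as in stage (ii).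

*Step 3.* The risks are attack of the silyl triflates on the MOM acetals and contact of N–Cl chlorine with the prenyl alkene. The fallback sets out from 4 and comes back at 7. Compound 4 is silylated alone (TIPSOTf, 2,6-lutidine) and 5 is isolated. Its lithium enolate (LiHMDS, −78 °C) is acylated with CF3CO2CH2CF3 to the trifluoromethyl 1,3-diketone F4. MsN3/Et3N/H2O in MeCN then effects detrifluoroacetylative diazo transfer to the diazoketone F5. One equivalent of HCl in Et2O at −20 °C gives 7, so no electrophilic chlorine ever meets an alkene.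

*Step 4.* The risks are dominant O-geranylation and dialkylation, which leave a low yield of 10. The fallback sets out from 8 and 9 and comes back at 11, skipping 10. Compound 8 is iodinated (NIS, cat. TFA, MeCN) to 4-hydroxy-3-iodobenzaldehyde F6, which is silylated (TIPSCl, imidazole) to 3-iodo-4-(triisopropylsilyloxy)benzaldehyde F7. Compound 9 is converted with Bu3SnLi (THF, −78 °C) into (E)-geranyltributylstannane F8. A Stille coupling of F7 with F8 (Pd2(dba)3, AsPh3, LiCl, DMF, 70 °C) joins them at the unsubstituted allyl terminus.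

**Further compounds**
F1 | step 6 | {2-[4,6-bis(methoxymethoxy)-3-prenyl-2-(triisopropylsilyloxy)phenyl]-2-oxoethyl}triphenylphosphonium chloride | [Cl-].O=C(C[P+](c1ccccc1)(c1ccccc1)c1ccccc1)c1c(OCOC)cc(OCOC)c(CC=C(C)C)c1O[Si](C(C)C)(C(C)C)C(C)C
F2 | step 6 | 1-[4,6-bis(methoxymethoxy)-3-prenyl-2-(triisopropylsilyloxy)phenyl]-2-(triphenylphosphoranylidene)ethanone | O=C(C=P(c1ccccc1)(c1ccccc1)c1ccccc1)c1c(OCOC)cc(OCOC)c(CC=C(C)C)c1O[Si](C(C)C)(C(C)C)C(C)C
F3 | step 6 | (E)-3-(3-geranyl-4-TIPSO-phenyl)-1-[4,6-bis(methoxymethoxy)-3-prenyl-2-TIPSO-phenyl]prop-2-en-1-one | CC(C)=CCC/C(C)=C/Cc1cc(/C=C/C(=O)c2c(OCOC)cc(OCOC)c(CC=C(C)C)c2O[Si](C(C)C)(C(C)C)C(C)C)ccc1O[Si](C(C)C)(C(C)C)C(C)C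
F4 | step 3 | 4,4,4-trifluoro-1-[4,6-bis(methoxymethoxy)-3-prenyl-2-(triisopropylsilyloxy)phenyl]butane-1,3-dione | O=C(CC(=O)C(F)(F)F)c1c(OCOC)cc(OCOC)c(CC=C(C)C)c1O[Si](C(C)C)(C(C)C)C(C)C
F5 | step 3 | 2-diazo-1-[4,6-bis(methoxymethoxy)-3-prenyl-2-(triisopropylsilyloxy)phenyl]ethanone | [N-]=[N+]=CC(=O)c1c(OCOC)cc(OCOC)c(CC=C(C)C)c1O[Si](C(C)C)(C(C)C)C(C)C
F6 | step 4 | 4-hydroxy-3-iodobenzaldehyde | O=Cc1ccc(O)c(I)c1
F7 | step 4 | 3-iodo-4-(triisopropylsilyloxy)benzaldehyde | O=Cc1ccc(O[Si](C(C)C)(C(C)C)C(C)C)c(I)c1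
F8 | step 4 | (E)-geranyltributylstannane | CC(C)=CCC/C(C)=C/C[Sn](CCCC)(CCCC)CCCC
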